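## Retrosynthetic overview

1. The target 16 is cut at the depside ester bond (ring A acyl carbon to O4 of ring B). This gives a ring A acid with its 4-OH silylated (9) and a ring B phenol with its acid benzylated (12). Both come from the same acid 9.
2. The strategy rests on one feature, identical in both rings: C1 carries the carboxyl carbon, its neighbours are C2–OMe and C6–pentyl, and the oxygen at C4 is para to C1. A C1≡C6 aryne flanked by the C2 methoxy group can therefore take up pentyl at C6 and CO2 at C1 in one operation.
3. Acid 9 is disconnected to the 3-methoxy-5-silyloxybenzyne 7, pentylmagnesium bromide 4 and CO2 5. Aryne 7 comes from fluoroarene 3 by lithiation between F and OMe and loss of LiF, and 3 comes from phenol 1.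
4. No ring is formed in the route. Both benzene rings are bought in 1, and rings A and B are joined in step 5.

Key step: step 2

Assumption: pentylmagnesium bromide 4 is taken as the commercial ether solution, so its preparation from 1-bromopentane and magnesium is not counted as a step.

## Route

Step 1
Reactants: 1 3-fluoro-5-methoxyphenol; 2 triisopropylsilyl chloride
Product: 3 (3-fluoro-5-methoxyphenoxy)triisopropylsilane
Conditions: imidazole, DMF, rt
Reagents that add atoms: triisopropylsilyl chloride (2), CC(C)[Si](Cl)(C(C)C)C(C)C
Why: Imidazole-mediated O-silylation of a phenol is routine, and the resulting bulky aryl silyl ether tolerates n-BuLi at low temperature and shields both of its ortho C–H bonds for the next step.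

Step 2
Reactants: 3 (3-fluoro-5-methoxyphenoxy)triisopropylsilane; 4 pentylmagnesium bromide; 5 carbon dioxide
Product: 9 2-methoxy-6-pentyl-4-(triisopropylsilyloxy)benzoic acid, via ortho-fluoroaryllithium 6 (not isolated), via 3-methoxy-5-silyloxybenzyne 7 (not isolated), via arylmagnesium bromide 8 (not isolated)
Conditions: n-BuLi (1.05 equiv), THF, −78 °C; C5H11MgBr (2 equiv), −78 °C to rt; dry CO2, −20 °C to rt; 1 M aq. HCl work-up
Reagents that add atoms: pentylmagnesium bromide (4), CCCCC[Mg]Br; carbon dioxide (5), O=C=O
Why: n-BuLi removes the proton between F and OMe (directed ortho-metalation at the most acidic site, the only one not screened by the silyl ether) to give aryllithium 6, which loses LiF on warming in the presence of the Grignard reagent to give aryne 7. Pentylmagnesium bromide then adds across the strained triple bond (carbomagnesiation) at the carbon remote from the methoxy group, because the inductively withdrawing oxygen distorts the aryne and stabilises and chelates the metal-bearing carbon next to it; the arylmagnesium 8 so formed is carboxylated by CO2 and the acid is released on acidification. The closest known reaction type is the three-component coupling of 3-alkoxybenzynes, generated from lithiated fluoroanisoles, with Grignard reagents and electrophiles such as CO2. No ring is closed and no stereocentre is formed; the step makes the C6–pentyl and C1–carboxyl bonds in one flask. Two selectivities are needed: site-selective metalation, secured by the F/OMe pair and the bulk of the triisopropylsilyl group, and regioselective addition to the aryne, secured by the methoxy group beside the triple bond. Butyl transfer is limited by consuming n-BuLi completely at −78 °C before the excess Grignard reagent is added.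

Step 3
Reactants: 9 2-methoxy-6-pentyl-4-(triisopropylsilyloxy)benzoic acid (first portion); 10 benzyl bromide
Product: 11 benzyl 2-methoxy-6-pentyl-4-(triisopropylsilyloxy)benzoate
Conditions: KHCO3, DMF, rt
Reagents that add atoms: benzyl bromide (10), BrCc1ccccc1
Why: O-alkylation of the carboxylate is an SN2 reaction at the benzylic carbon and is therefore insensitive to the hindrance around the 2,6-disubstituted carboxyl group, while bicarbonate is too weak a base to cleave the aryl silyl ether.

Step 4
Reactants: 11 benzyl 2-methoxy-6-pentyl-4-(triisopropylsilyloxy)benzoate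
Product: 12 benzyl 4-hydroxy-2-methoxy-6-pentylbenzoate
Conditions: TBAF, AcOH, THF, 0 °C
Reagents that add atoms: none
Why: Fluoride-induced cleavage of an aryl silyl ether is fast and driven by Si–F bond formation, and the acetic acid buffer keeps the benzyl ester untouched.

Step 5
Reactants: 9 2-methoxy-6-pentyl-4-(triisopropylsilyloxy)benzoic acid (second portion); 12 benzyl 4-hydroxy-2-methoxy-6-pentylbenzoate
Product: 14 benzyl 2-methoxy-4-{[2-methoxy-6-pentyl-4-(triisopropylsilyloxy)benzoyl]oxy}-6-pentylbenzoate, via mixed trifluoroacetic anhydride 13 (not isolated)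
Conditions: (CF3CO)2O, toluene, 0 °C to rt
Reagents that add atoms: none
Why: This is the classical depside esterification, in which trifluoroacetic anhydride turns the hindered, electron-rich acid into a mixed anhydride that ionises to a stabilised aroyl cation and acylates the unhindered phenol oxygen, under anhydrous acid that the benzyl ester and the aryl silyl ether tolerate.

Step 6
Reactants: 14 benzyl 2-methoxy-4-{[2-methoxy-6-pentyl-4-(triisopropylsilyloxy)benzoyl]oxy}-6-pentylbenzoate
Product: 15 benzyl 4-[(4-hydroxy-2-methoxy-6-pentylbenzoyl)oxy]-2-methoxy-6-pentylbenzoate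
Conditions: TBAF, AcOH, THF, 0 °C
Reagents that add atoms: none
Why: Buffered fluoride desilylation frees the ring A phenol, and the acetic acid buffer keeps the medium from becoming basic enough to cleave or transesterify the aryl ester linkage.

Step 7
Reactants: 15 benzyl 4-[(4-hydroxy-2-methoxy-6-pentylbenzoyl)oxy]-2-methoxy-6-pentylbenzoate
Product: 16 4-O-demethylplanaic acid
Conditions: H2 (1 atm), 10% Pd/C, EtOAc, rt
Reagents that add atoms: none
Why: Hydrogenolysis of the benzyl ester over Pd/C is neutral and should leave the depside ester, the phenol and both arenes unchanged.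

## Compound list

1 | 3-fluoro-5-methoxyphenol | COc1cc(O)cc(F)c1 | starting material
2 | triisopropylsilyl chloride | CC(C)[Si](Cl)(C(C)C)C(C)C | starting material
3 | (3-fluoro-5-methoxyphenoxy)triisopropylsilane | COc1cc(F)cc(O[Si](C(C)C)(C(C)C)C(C)C)c1 | intermediate
4 | pentylmagnesium bromide | CCCCC[Mg]Br | starting material
5 | carbon dioxide | O=C=O | starting material
6 | [2-fluoro-6-methoxy-4-(triisopropylsilyloxy)phenyl]lithium | COc1cc(O[Si](C(C)C)(C(C)C)C(C)C)cc(F)c1[Li] | intermediate
7 | 3-methoxy-5-(triisopropylsilyloxy)benzyne | COC1=CC(O[Si](C(C)C)(C(C)C)C(C)C)=CC#C1 | intermediate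
8 | [2-methoxy-6-pentyl-4-(triisopropylsilyloxy)phenyl]magnesium bromide | CCCCCc1cc(O[Si](C(C)C)(C(C)C)C(C)C)cc(OC)c1[Mg]Br | intermediate
9 | 2-methoxy-6-pentyl-4-(triisopropylsilyloxy)benzoic acid | CCCCCc1cc(O[Si](C(C)C)(C(C)C)C(C)C)cc(OC)c1C(=O)O | intermediate
10 | benzyl bromide | BrCc1ccccc1 | starting material
11 | benzyl 2-methoxy-6-pentyl-4-(triisopropylsilyloxy)benzoate | CCCCCc1cc(O[Si](C(C)C)(C(C)C)C(C)C)cc(OC)c1C(=O)OCc1ccccc1 | intermediate
12 | benzyl 4-hydroxy-2-methoxy-6-pentylbenzoate | CCCCCc1cc(O)cc(OC)c1C(=O)OCc1ccccc1 | intermediate
13 | 2-methoxy-6-pentyl-4-(triisopropylsilyloxy)benzoic trifluoroacetic anhydride | CCCCCc1cc(O[Si](C(C)C)(C(C)C)C(C)C)cc(OC)c1C(=O)OC(=O)C(F)(F)F | intermediate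
14 | benzyl 2-methoxy-4-{[2-methoxy-6-pentyl-4-(triisopropylsilyloxy)benzoyl]oxy}-6-pentylbenzoate | CCCCCc1cc(OC(=O)c2c(CCCCC)cc(O[Si](C(C)C)(C(C)C)C(C)C)cc2OC)cc(OC)c1C(=O)OCc1ccccc1 | intermediate
15 | benzyl 4-[(4-hydroxy-2-methoxy-6-pentylbenzoyl)oxy]-2-methoxy-6-pentylbenzoate | CCCCCc1cc(OC(=O)c2c(CCCCC)cc(O)cc2OC)cc(OC)c1C(=O)OCc1ccccc1 | intermediate
16 | 4-O-demethylplanaic acid, 4-[(4-hydroxy-2-methoxy-6-pentylbenzoyl)oxy]-2-methoxy-6-pentylbenzoic acid | CCCCCc1cc(OC(=O)c2c(CCCCC)cc(O)cc2OC)cc(OC)c1C(=O)O | target

## Summary

Total step count: 7. Longest linear sequence: 7 (steps 1 to 7; acid 9 from step 2 also enters step 5 directly as the ring A donor).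

Steps most likely to fail:

Step 2. The aryne may take up butyl instead of pentyl or be consumed by aryllithium 6 to give biaryls, carbomagnesiation by the alkyl Grignard reagent may be sluggish, or some metalation may occur next to the silyloxy group and lead to the wrong aryne. The fallback avoids the aryne and sets out from 3. The same lithiation is run, but aryllithium 6 is trapped with CO2 at −78 °C before LiF is lost, which should give 2-fluoro-6-methoxy-4-(triisopropylsilyloxy)benzoic acid F1. F1 is then treated with an excess of pentylmagnesium bromide 4 in THF (0 °C to reflux). Carboxylate-directed nucleophilic aromatic substitution, a known reaction of unprotected ortho-fluorobenzoic acids with Grignard reagents, should replace fluoride, the better leaving group, rather than methoxide by pentyl. The route is rejoined at 9.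

Step 5. Acylation by the doubly ortho-substituted aroyl donor may be slow, so that trifluoroacetylation of the phenol competes, or the acid may cause loss of the silyl group followed by self-condensation. The fallback changes the activation from an acid-promoted mixed anhydride to a base-promoted acyl chloride coupling and sets out from 9. Treatment with 1-chloro-N,N,2-trimethylprop-1-en-1-amine in CH2Cl2 under neutral conditions should give 2-methoxy-6-pentyl-4-(triisopropylsilyloxy)benzoyl chloride F2. F2 then acylates phenol 12 with Et3N and DMAP in CH2Cl2, and the route is rejoined at 14.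

Step 6. Fluoride or the liberated phenoxide may cleave the depside aryl ester or transfer the acyl group during desilylation. The fallback removes the silyl ether from the late stage and sets out from 12. O-benzylation (BnBr, K2CO3, DMF) should give benzyl 4-(benzyloxy)-2-methoxy-6-pentylbenzoate F3. Saponification of the hindered ester (KOH, DMSO–H2O, 90 °C) should give 4-(benzyloxy)-2-methoxy-6-pentylbenzoic acid F4. F4 is coupled with a further portion of 12 by trifluoroacetic anhydride in toluene, through 4-(benzyloxy)-2-methoxy-6-pentylbenzoic trifluoroacetic anhydride F5 (not isolated), to give benzyl 4-{[4-(benzyloxy)-2-methoxy-6-pentylbenzoyl]oxy}-2-methoxy-6-pentylbenzoate F6. A single hydrogenolysis (H2, Pd/C, EtOAc) then removes both benzyl groups, and the route is rejoined at 16.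

Further compounds
F1 | step 2 | 2-fluoro-6-methoxy-4-(triisopropylsilyloxy)benzoic acid | COc1cc(O[Si](C(C)C)(C(C)C)C(C)C)cc(F)c1C(=O)O
F2 | step 5 | 2-methoxy-6-pentyl-4-(triisopropylsilyloxy)benzoyl chloride | CCCCCc1cc(O[Si](C(C)C)(C(C)C)C(C)C)cc(OC)c1C(=O)Cl
F3 | step 6 | benzyl 4-(benzyloxy)-2-methoxy-6-pentylbenzoate | CCCCCc1cc(OCc2ccccc2)cc(OC)c1C(=O)OCc1ccccc1
F4 | step 6 | 4-(benzyloxy)-2-methoxy-6-pentylbenzoic acid | CCCCCc1cc(OCc2ccccc2)cc(OC)c1C(=O)O
F5 | step 6 | 4-(benzyloxy)-2-methoxy-6-pentylbenzoic trifluoroacetic anhydride | CCCCCc1cc(OCc2ccccc2)cc(OC)c1C(=O)OC(=O)C(F)(F)F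
F6 | step 6 | benzyl 4-{[4-(benzyloxy)-2-methoxy-6-pentylbenzoyl]oxy}-2-methoxy-6-pentylbenzoate | CCCCCc1cc(OC(=O)c2c(CCCCC)cc(OCc3ccccc3)cc2OC)cc(OC)c1C(=O)OCc1ccccc1
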